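The side chain is cut at C1'–C2' and C3'–CH3, so that the (E)-trisubstituted C2'=C3' olefin, which carries a methyl group on C3' and the aryloxymethyl carbon C1' (bound through oxygen to C5 of the phthalide benzene ring) on C2', arises from a terminal alkyne. Zirconium-catalysed syn-methylalumination of enyne 11 and capture of the resulting (E)-alkenylalane by aryl chloromethyl ether 19 form both bonds, fix the olefin geometry and join chain to arene in one operation. The precursors are a C13 (E)-enyne with a silylated tertiary alcohol and a 4-silyloxy-6-methoxyphthalide bearing OCH2Cl on C5; fluoride then removes both silyl groups.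

Key step: step 12

Remark on the chemistry: the phthalide is numbered as 2-benzofuran-1(3H)-one (C1 lactone carbonyl, C3 lactone CH2, C4 OH, C5 O-side chain, C6 OCH3), and the side chain runs from C1' (OCH2) to C11' (carbinol carbon). Geranyl acetate is bought as the acetate of geraniol. The methylthiomethyl group is placed on the benzoate before the lactone is built, so that only one phenol is free when the lactone carbon is introduced.

**Fragment A: enyne 11**

Step 1
Reactants: 1 geranyl acetate [(2E)-3,7-dimethylocta-2,6-dien-1-yl acetate]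
Product: 3 (2E)-7-hydroxy-3,7-dimethyloct-2-en-1-yl acetate, via alkylmercury acetate 2 (not isolated)
Conditions: Hg(OAc)2 (1.05 equiv), THF/H2O 1:1, 0 °C to rt; then NaBH4, 3 M NaOH, 0 °C
Reagents that add atoms: water, O
Why: Oxymercuration–demercuration: divalent mercury adds to the more electron-rich 6,7-olefin (the 2,3-olefin is deactivated by the allylic acetate), water opens the mercurinium ion at the tertiary carbon (Markovnikov) and NaBH4 replaces mercury by hydrogen, so no stereocentre survives and the (2E)-olefin is untouched.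

Step 2
Reactants: 3 (2E)-7-hydroxy-3,7-dimethyloct-2-en-1-yl acetate
Product: 4 (2E)-3,7-dimethyl-7-[(triethylsilyl)oxy]oct-2-en-1-yl acetate
Conditions: Et3SiOTf (1.3 equiv), 2,6-lutidine (2 equiv), CH2Cl2, −78 to 0 °C
Reagents that add atoms: triethylsilyl trifluoromethanesulfonate, CC[Si](CC)(CC)OS(=O)(=O)C(F)(F)F
Why: Silyl triflate silylation of a hindered tertiary alcohol under 2,6-lutidine buffering, which leaves the allylic acetate intact.

Step 3
Reactants: 4 (2E)-3,7-dimethyl-7-[(triethylsilyl)oxy]oct-2-en-1-yl acetate
Product: 5 (2E)-3,7-dimethyl-7-[(triethylsilyl)oxy]oct-2-en-1-ol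
Conditions: K2CO3 (0.3 equiv), MeOH, 0 °C to rt
Reagents that add atoms: none
Why: Base-catalysed transesterification (methanolysis) removes the acetate, while the tertiary triethylsilyl ether is stable to K2CO3 in methanol.

Step 4
Reactants: 5 (2E)-3,7-dimethyl-7-[(triethylsilyl)oxy]oct-2-en-1-ol
Product: 7 {[(6E)-8-chloro-2,6-dimethyloct-6-en-2-yl]oxy}triethylsilane, via allylic mesylate 6 (not isolated)
Conditions: MsCl (1.3 equiv), LiCl (3 equiv), 2,4,6-collidine (2 equiv), DMF, 0 °C
Reagents that add atoms: lithium chloride, [Li+].[Cl-]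
Why: Collington–Meyers chlorination: the primary allylic mesylate formed in the flask is displaced by chloride in an SN2 reaction without allylic transposition or loss of the E geometry, and collidine keeps the medium non-acidic for the silyl ether.

Step 5
Reactants: 7 {[(6E)-8-chloro-2,6-dimethyloct-6-en-2-yl]oxy}triethylsilane; 8 1-(trimethylsilyl)propyne
Product: 10 (5E)-6,10-dimethyl-10-[(triethylsilyl)oxy]-1-(trimethylsilyl)undec-5-en-1-yne, via lithiated silylpropyne 9 (not isolated)
Conditions: 8 (1.5 equiv), n-BuLi (1.4 equiv), THF, −78 to −20 °C; then 7, −78 °C to rt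
Reagents that add atoms: none
Why: Propargylic lithiation of 8 followed by SN2 alkylation of the primary allylic chloride; the silyl group blocks the alkyne terminus and steers bond formation to the propargylic carbon, and the E-olefin is not involved.

Step 6
Reactants: 10 (5E)-6,10-dimethyl-10-[(triethylsilyl)oxy]-1-(trimethylsilyl)undec-5-en-1-yne
Product: 11 (5E)-6,10-dimethyl-10-[(triethylsilyl)oxy]undec-5-en-1-yne [the same compound may be named (E)-2,6-dimethyl-2-(triethylsilyloxy)undec-6-en-10-yne]
Conditions: K2CO3 (0.5 equiv), MeOH, rt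
Reagents that add atoms: none
Why: Methoxide-mediated protodesilylation of the alkynylsilane (C(sp)–Si cleavage), to which the tertiary silyl ether is inert.

**Fragment B: aryl chloromethyl ether 19**

Step 7
Reactants: 12 methyl 3,4-dihydroxy-5-methoxybenzoate; 13 chloromethyl methyl sulfide
Product: 14 methyl 3-hydroxy-5-methoxy-4-[(methylsulfanyl)methoxy]benzoate
Conditions: NaH (1.0 equiv), DMF, 0 °C; then 13 (1.05 equiv), 0 °C to rt
Reagents that add atoms: none
Why: Williamson etherification of the monophenoxide: one equivalent of NaH deprotonates the 4-OH, which is para to the ester and the most acidic, so the sulfide alkylates O4 and leaves the 3-OH free.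

Step 8
Reactants: 14 methyl 3-hydroxy-5-methoxy-4-[(methylsulfanyl)methoxy]benzoate
Product: 15 methyl 2-formyl-3-hydroxy-5-methoxy-4-[(methylsulfanyl)methoxy]benzoate
Conditions: MgCl2 (2 equiv), Et3N (4 equiv), (CH2O)n (6 equiv), MeCN, reflux; dilute HCl work-up
Reagents that add atoms: paraformaldehyde (formaldehyde), C=O
Why: Casnati–Skattebøl magnesium-mediated ortho-formylation: formaldehyde is delivered within the magnesium phenoxide to the only free ortho position of the 3-OH (C2, also para to the methoxy group), and hydride transfer to a second formaldehyde gives the salicylaldehyde.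

Step 9
Reactants: 15 methyl 2-formyl-3-hydroxy-5-methoxy-4-[(methylsulfanyl)methoxy]benzoate
Product: 17 4-hydroxy-6-methoxy-5-[(methylsulfanyl)methoxy]-2-benzofuran-1(3H)-one, via hydroxymethyl benzoate 16 (not isolated)
Conditions: NaBH4 (1.2 equiv), THF/MeOH, 0 °C; then 1 M HCl, rt
Reagents that add atoms: none
Why: Borohydride reduction of the aldehyde gives the ortho-hydroxymethyl benzoate, which closes by intramolecular transesterification (5-exo-trig lactonisation) to the phthalide; ester, O,S-acetal and phenol are inert to NaBH4.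

Step 10
Reactants: 17 4-hydroxy-6-methoxy-5-[(methylsulfanyl)methoxy]-2-benzofuran-1(3H)-one
Product: 18 4-[(tert-butyldimethylsilyl)oxy]-6-methoxy-5-[(methylsulfanyl)methoxy]-2-benzofuran-1(3H)-one
Conditions: TBSCl (1.3 equiv), imidazole (2.5 equiv), DMF, rt
Reagents that add atoms: tert-butyldimethylsilyl chloride, CC(C)(C)[Si](C)(C)Cl
Why: Imidazole-promoted silylation of the phenol; masking O4 keeps it from closing onto C1' as a methylenedioxy ring in steps 11 and 12 and from protonating the alane.

Step 11
Reactants: 18 4-[(tert-butyldimethylsilyl)oxy]-6-methoxy-5-[(methylsulfanyl)methoxy]-2-benzofuran-1(3H)-one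
Product: 19 4-[(tert-butyldimethylsilyl)oxy]-5-(chloromethoxy)-6-methoxy-2-benzofuran-1(3H)-one
Conditions: SO2Cl2 (1.05 equiv), CH2Cl2, −20 to 0 °C; volatiles removed in vacuo, toluene chase; used crude
Reagents that add atoms: sulfuryl chloride, O=S(=O)(Cl)Cl
Why: Chlorinative cleavage of an O,S-acetal: S-chlorination by SO2Cl2 and fragmentation release CH3SCl and an aryloxymethyl cation that chloride captures; sulfur reacts far faster than the lactone-deactivated arene, and the volatile co-products leave on evaporation.

**Union and deprotection**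

Step 12
Reactants: 11 (5E)-6,10-dimethyl-10-[(triethylsilyl)oxy]undec-5-en-1-yne; 19 4-[(tert-butyldimethylsilyl)oxy]-5-(chloromethoxy)-6-methoxy-2-benzofuran-1(3H)-one; 20 trimethylaluminium
Product: 22 4-[(tert-butyldimethylsilyl)oxy]-6-methoxy-5-{[(2E,6E)-3,7,11-trimethyl-11-[(triethylsilyl)oxy]dodeca-2,6-dien-1-yl]oxy}-2-benzofuran-1(3H)-one, via alkenyldimethylalane 21 (not isolated)
Conditions: 11 (1.3 equiv), Al(CH3)3 (2.6 equiv), Cp2ZrCl2 (0.25 equiv), CH2Cl2, 0 °C to rt; volatiles including excess Al(CH3)3 removed in vacuo; CH2Cl2, 19 (1.0 equiv), −30 to 0 °C; aq potassium sodium tartrate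
Reagents that add atoms: none
Why: Proposed new method: Al(CH3)3 and Cp2ZrCl2 form a methylzirconocene–aluminium species that adds CH3 and metal syn across the terminal alkyne of 11 with CH3 on the internal carbon (C3'), and transmetalation to aluminium gives the (E)-alkenyldimethylalane 21. Once free Al(CH3)3 has been pumped off, the Lewis-acidic aluminium of 21 assists ionisation of the C–Cl bond of 19, and the alkenyl group is transferred to the aryloxymethyl carbon with retention at the sp2 carbon, forming C1'–C2'. The closest known reaction type is Negishi methylalumination with capture of the alkenylalane by chloromethyl methyl ether; new here is an aryl chloromethyl ether as the electrophile, whose cation is less stabilised but still oxygen-assisted. No ring is closed and no stereocentre is formed; the E geometry of C2'=C3' follows from syn addition plus retentive transfer, and the C6'=C7' olefin is a spectator. The step needs terminal regioselectivity (inherent to the zirconium-catalysed addition to 1-alkynes), alkenyl rather than methyl transfer (the sp2 carbon migrates preferentially from mixed alanes) and chemoselectivity for C–Cl over the lactone and the two silyl ethers, which the neutral alane, the low temperature and the absence of free Al(CH3)3 should secure.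

Step 13
Reactants: 22 4-[(tert-butyldimethylsilyl)oxy]-6-methoxy-5-{[(2E,6E)-3,7,11-trimethyl-11-[(triethylsilyl)oxy]dodeca-2,6-dien-1-yl]oxy}-2-benzofuran-1(3H)-one
Product: 23 farnesylemefuranone E, 4-hydroxy-5-{[(2E,6E)-11-hydroxy-3,7,11-trimethyldodeca-2,6-dien-1-yl]oxy}-6-methoxy-2-benzofuran-1(3H)-one
Conditions: Bu4NF (3 equiv), THF, 0 °C to rt; aq NH4Cl
Reagents that add atoms: none
Why: Fluoride-mediated desilylation: the aryl silyl ether should cleave at once and the tertiary triethylsilyl ether on warming, while the lactone, the allyl aryl ether and both E-olefins are stable to Bu4NF.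

**Compound list**

1 | geranyl acetate, (2E)-3,7-dimethylocta-2,6-dien-1-yl acetate | CC(=O)OC/C=C(\C)CCC=C(C)C | starting material
2 | (2E)-6-(acetoxymercurio)-7-hydroxy-3,7-dimethyloct-2-en-1-yl acetate (racemic at C6) | CC(=O)OC/C=C(\C)CCC([Hg]OC(C)=O)C(C)(C)O | intermediate
3 | (2E)-7-hydroxy-3,7-dimethyloct-2-en-1-yl acetate | CC(=O)OC/C=C(\C)CCCC(C)(C)O | intermediate
4 | (2E)-3,7-dimethyl-7-[(triethylsilyl)oxy]oct-2-en-1-yl acetate | CC(=O)OC/C=C(\C)CCCC(C)(C)O[Si](CC)(CC)CC | intermediate
5 | (2E)-3,7-dimethyl-7-[(triethylsilyl)oxy]oct-2-en-1-ol | OC/C=C(\C)CCCC(C)(C)O[Si](CC)(CC)CC | intermediate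
6 | (2E)-3,7-dimethyl-7-[(triethylsilyl)oxy]oct-2-en-1-yl methanesulfonate | CS(=O)(=O)OC/C=C(\C)CCCC(C)(C)O[Si](CC)(CC)CC | intermediate
7 | {[(6E)-8-chloro-2,6-dimethyloct-6-en-2-yl]oxy}triethylsilane | ClC/C=C(\C)CCCC(C)(C)O[Si](CC)(CC)CC | intermediate
8 | 1-(trimethylsilyl)propyne | CC#C[Si](C)(C)C | starting material
9 | [3-(trimethylsilyl)prop-2-yn-1-yl]lithium | [Li]CC#C[Si](C)(C)C | intermediate
10 | (5E)-6,10-dimethyl-10-[(triethylsilyl)oxy]-1-(trimethylsilyl)undec-5-en-1-yne | C[Si](C)(C)C#CCC/C=C(\C)CCCC(C)(C)O[Si](CC)(CC)CC | intermediate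
11 | (5E)-6,10-dimethyl-10-[(triethylsilyl)oxy]undec-5-en-1-yne | C#CCC/C=C(\C)CCCC(C)(C)O[Si](CC)(CC)CC | intermediate
12 | methyl 3,4-dihydroxy-5-methoxybenzoate | COC(=O)c1cc(O)c(O)c(OC)c1 | starting material
13 | chloromethyl methyl sulfide | CSCCl | starting material
14 | methyl 3-hydroxy-5-methoxy-4-[(methylsulfanyl)methoxy]benzoate | COC(=O)c1cc(O)c(OCSC)c(OC)c1 | intermediate
15 | methyl 2-formyl-3-hydroxy-5-methoxy-4-[(methylsulfanyl)methoxy]benzoate | COC(=O)c1cc(OC)c(OCSC)c(O)c1C=O | intermediate
16 | methyl 3-hydroxy-2-(hydroxymethyl)-5-methoxy-4-[(methylsulfanyl)methoxy]benzoate | COC(=O)c1cc(OC)c(OCSC)c(O)c1CO | intermediate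
17 | 4-hydroxy-6-methoxy-5-[(methylsulfanyl)methoxy]-2-benzofuran-1(3H)-one | COc1cc2c(c(O)c1OCSC)COC2=O | intermediate
18 | 4-[(tert-butyldimethylsilyl)oxy]-6-methoxy-5-[(methylsulfanyl)methoxy]-2-benzofuran-1(3H)-one | COc1cc2c(c(O[Si](C)(C)C(C)(C)C)c1OCSC)COC2=O | intermediate
19 | 4-[(tert-butyldimethylsilyl)oxy]-5-(chloromethoxy)-6-methoxy-2-benzofuran-1(3H)-one | COc1cc2c(c(O[Si](C)(C)C(C)(C)C)c1OCCl)COC2=O | intermediate
20 | trimethylaluminium | C[Al](C)C | starting material
21 | dimethyl[(1E,5E)-2,6,10-trimethyl-10-[(triethylsilyl)oxy]undeca-1,5-dien-1-yl]alane | C[Al](C)/C=C(\C)CC/C=C(\C)CCCC(C)(C)O[Si](CC)(CC)CC | intermediate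
22 | 4-[(tert-butyldimethylsilyl)oxy]-6-methoxy-5-{[(2E,6E)-3,7,11-trimethyl-11-[(triethylsilyl)oxy]dodeca-2,6-dien-1-yl]oxy}-2-benzofuran-1(3H)-one | COc1cc2c(c(O[Si](C)(C)C(C)(C)C)c1OC/C=C(\C)CC/C=C(\C)CCCC(C)(C)O[Si](CC)(CC)CC)COC2=O | intermediate
23 | farnesylemefuranone E, 4-hydroxy-5-{[(2E,6E)-11-hydroxy-3,7,11-trimethyldodeca-2,6-dien-1-yl]oxy}-6-methoxy-2-benzofuran-1(3H)-one | COc1cc2c(c(O)c1OC/C=C(\C)CC/C=C(\C)CCCC(C)(C)O)COC2=O | target

**Count**

Total step count: 13 (six to enyne 11, five to chloride 19, union, deprotection).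
Longest linear sequence: 8 steps (steps 1–6, 12 and 13, from geranyl acetate 1).

**Steps most likely to fail**

1. Step 12 (proposed new method). The aryloxymethyl cation released from 19 may not be captured by the alkenyl group fast enough. Competing processes are methyl transfer from aluminium, closure of the cation onto the neighbouring silyloxy oxygen with loss of the silyl group, Prins-type attack by the C6'=C7' olefin, and Lewis-acid ionisation of the newly formed allyl aryl ether. The fallback uses known chemistry, sets out from 11 and 18 and comes back at 22. Enyne 11 is methylaluminated as in step 12 to alane 21, which n-BuLi (hexane/THF, −78 °C) converts into the lithium alkenylaluminate F1. Paraformaldehyde then gives the (2E,6E)-allylic alcohol F2, the standard carboalumination–hydroxymethylation route to (E)-3-methylalk-2-en-1-ols. In parallel, the methylthiomethyl group of 18 is removed with HgCl2/CaCO3 in aqueous MeCN to give the phenol F3. Mitsunobu etherification of F3 with F2 (PPh3, DIAD, THF, 0 °C) forms the O–C1' bond and should give 22, which continues with step 13. Step 11 is then no longer needed.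

2. Step 8. Substitution at C2 is crowded between the ester and the phenoxide on an ester-deactivated ring, so it may be slow or incomplete, and the aldehyde may react further on prolonged heating. The fallback sets out from 14 and comes back at 17. Phenol 14, PhB(OH)2 and paraformaldehyde with catalytic propionic acid in refluxing toluene (water removal) should give the benzodioxaborin F4 by boron-templated ortho-hydroxymethylation. Transesterification with propane-1,3-diol frees the hydroxymethyl benzoate 16, which lactonises to 17 on brief acid treatment. The carbon enters at the alcohol oxidation level, so no hydride step is needed and steps 8 and 9 are both replaced. Peroxide cleavage of the boronate is avoided because of the thioether.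

3. Step 5. The propargyl anion may attack in an SN2' sense or through its silicon-bearing terminus (allenyl product), or act as a base and eliminate the allylic chloride. The fallback sets out from 7 and comes back at 11. Alkylation of the lithium enolate of tert-butyl acetate (LiN(i-Pr)2, THF, −78 °C) with 7 should give the tert-butyl ester F5. Reduction with i-Bu2AlH (CH2Cl2, −78 °C) gives the aldehyde F6. Ohira–Bestmann homologation (dimethyl (1-diazo-2-oxopropyl)phosphonate, K2CO3, MeOH, rt) turns the aldehyde carbon into C3' and adds C2', giving the terminal alkyne 11 directly, so step 6 is not needed.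

**Further compounds**

F1 | step 12 | lithium butyl(dimethyl)[(1E,5E)-2,6,10-trimethyl-10-[(triethylsilyl)oxy]undeca-1,5-dien-1-yl]aluminate | [Li+].CCCC[Al-](C)(C)/C=C(\C)CC/C=C(\C)CCCC(C)(C)O[Si](CC)(CC)CC
F2 | step 12 | (2E,6E)-3,7,11-trimethyl-11-[(triethylsilyl)oxy]dodeca-2,6-dien-1-ol | OC/C=C(\C)CC/C=C(\C)CCCC(C)(C)O[Si](CC)(CC)CC
F3 | step 12 | 4-[(tert-butyldimethylsilyl)oxy]-5-hydroxy-6-methoxy-2-benzofuran-1(3H)-one | COc1cc2c(c(O[Si](C)(C)C(C)(C)C)c1O)COC2=O
F4 | step 8 | methyl 7-methoxy-8-[(methylsulfanyl)methoxy]-2-phenyl-4H-1,3,2-benzodioxaborine-5-carboxylate | COC(=O)c1cc(OC)c(OCSC)c2OB(c3ccccc3)OCc12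
F5 | step 5 | tert-butyl (4E)-5,9-dimethyl-9-[(triethylsilyl)oxy]dec-4-enoate | CC(C)(C)OC(=O)CC/C=C(\C)CCCC(C)(C)O[Si](CC)(CC)CC
F6 | step 5 | (4E)-5,9-dimethyl-9-[(triethylsilyl)oxy]dec-4-enal | O=CCC/C=C(\C)CCCC(C)(C)O[Si](CC)(CC)CC
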